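**Plan**
- Retrosynthesis: cut C11'=C12' and C11=C12 (two Wittig reactions: C15 salt + C10 dialdehyde + C15 salt). In each C15 half, cut the vinyl/phosphonium unit back to a 2-allyl-β-ionone, the side-chain alkene C2''=C3'' (cross-metathesis of the allyl group), and last the ring bond C1–C6.
- Enabling feature: in each ring the quaternary C1 (two methyls) lies between the C2 stereocentre and C6 of the C5=C6 alkene. C1 with its methyls, C2, C3, C4, C5, the C5 methyl and the first two side-chain carbons are the ten carbons of a ring-opened limonene (isopropenyl carbon = C1, limonene C4 = C2).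
- Forward: (R)-limonene is ozonolysed, extended to a dienone and cyclized to the prenyl-bearing ring first, then carried to its C15 salt and joined to the C10 dialdehyde. (S)-Limonene follows the same path, and the diol-bearing ring is closed last by cation–olefin cyclization (C1'–C6') of the seco-limonene dienone.
- Stereochemistry: C2 (R) is C4 of (R)-limonene and C2' (S) is C4 of (S)-limonene, both carried through untouched. The E-alkenes come from the Saucy–Marbet/isomerisation sequence, the Wittig reactions and thermal equilibration.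

Key step: step 14

Remark: carotenoid numbering is used (C1 = CMe2, C2 = stereocentre, C5=C6 = ring alkene; primes for the diol-bearing half, double primes for side-chain carbons). Carbinol epimers, allene axes and the 5,6-alkene geometry of the acyclic dienones are left as mixtures because these elements are erased in later steps.

**Step 1**
Reactants: 1 (R)-(+)-limonene
Product: 3 (3R)-6-oxo-3-(prop-1-en-2-yl)heptanal, via limonene ozonide 2 (not isolated)
Conditions: O3 (1.0 equiv, Sudan Red 7B end point), CH2Cl2, −78 °C; then PPh3, −78 °C → rt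
Reagents that add atoms: ozone, [O-][O+]=O
Why: Ozone attacks the electron-rich trisubstituted ring alkene faster than the 1,1-disubstituted isopropenyl group, and reductive work-up of the ozonide (Criegee ozonolysis) opens the limonene ring to the keto aldehyde without touching the stereocentre.

**Step 2**
Reactants: 3 (3R)-6-oxo-3-(prop-1-en-2-yl)heptanal
Product: 4 (5R)-5-(prop-1-en-2-yl)oct-7-en-2-one
Conditions: Ph3PCH3Br, KN(SiMe3)2, THF, 0 °C; then 3, −78 → 0 °C
Reagents that add atoms: methyltriphenylphosphonium bromide, C[P+](c1ccccc1)(c1ccccc1)c1ccccc1.[Br-]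
Why: Wittig methylenation with Ph3P=CH2 at low temperature takes the aldehyde and leaves the less electrophilic methyl ketone, turning the two-carbon stub into the allyl group that later carries the side chain.

**Step 3**
Reactants: 4 (5R)-5-(prop-1-en-2-yl)oct-7-en-2-one
Product: 5 (6R)-3-methyl-6-(prop-1-en-2-yl)non-8-en-1-yn-3-ol (both C3 epimers)
Conditions: HC≡CMgBr (1.5 equiv), THF, 0 °C → rt; aq. NH4Cl
Reagents that add atoms: ethynylmagnesium bromide, C#C[Mg]Br
Why: Grignard 1,2-addition of the acetylide to the methyl ketone delivers the two carbons that become C6 and C7; the carbinol centre forms as both epimers, which is harmless because it becomes sp2 in step 4.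

**Step 4**
Reactants: 5 (6R)-3-methyl-6-(prop-1-en-2-yl)non-8-en-1-yn-3-ol
Product: 9 (3E,9R)-6-methyl-9-(prop-1-en-2-yl)dodeca-3,5,11-trien-2-one (5E/5Z mixture), via mixed ketal 6 (not isolated), via isopropenyl ether 7 (not isolated), via allenyl ketone 8 (not isolated)
Conditions: 2-methoxypropene (3 equiv), p-TsOH (0.5 mol%), toluene, 100 °C (sealed); then NaOMe (10 mol%), MeOH, 0 °C
Reagents that add atoms: 2-methoxypropene, COC(C)=C
Why: Saucy–Marbet reaction: acid-catalysed exchange gives the propargyl isopropenyl ether, its [3,3] shift (propargyl Claisen) gives the β-allenyl ketone, and base-mediated prototropic isomerisation gives the conjugated (3E)-dienone of the pseudoionone type, the 5,6-geometry being irrelevant because that bond becomes the ring alkene.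

**Step 5**
Reactants: 9 (3E,9R)-6-methyl-9-(prop-1-en-2-yl)dodeca-3,5,11-trien-2-one
Product: 10 (E)-4-[(5R)-2,6,6-trimethyl-5-(prop-2-en-1-yl)cyclohex-1-en-1-yl]but-3-en-2-one
Conditions: conc. H2SO4 (4 equiv), CH2Cl2, −20 → −10 °C, 10 min; then ice/NaHCO3
Reagents that add atoms: none
Why: The same cation–olefin ring closure as in the key step, run here in the (R)-series: protonation of the isopropenyl group, capture of the C1 cation by C6 and loss of H6 should give the conjugated ring alkene (pseudoionone-type cyclization), with C2 carried over unchanged from (R)-limonene.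

**Step 6**
Reactants: 10 (E)-4-[(5R)-2,6,6-trimethyl-5-(prop-2-en-1-yl)cyclohex-1-en-1-yl]but-3-en-2-one
Product: 11 (E)-4-[(5R)-2,6,6-trimethyl-5-(3-methylbut-2-en-1-yl)cyclohex-1-en-1-yl]but-3-en-2-one
Conditions: 2-methyl-2-butene (co-solvent, excess), second-generation Grubbs catalyst RuCl2(=CHPh)(PCy3)(H2IMes) (5 mol%), CH2Cl2, 40 °C (sealed)
Reagents that add atoms: 2-methyl-2-butene, CC=C(C)C
Why: Olefin cross-metathesis of the monosubstituted allyl alkene with 2-methyl-2-butene installs the prenyl group, while the tetrasubstituted ring alkene and the hindered conjugated enone alkene are poor metathesis substrates.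

**Step 7**
Reactants: 11 (E)-4-[(5R)-2,6,6-trimethyl-5-(3-methylbut-2-en-1-yl)cyclohex-1-en-1-yl]but-3-en-2-one
Product: 12 (1E)-3-methyl-1-[(5R)-2,6,6-trimethyl-5-(3-methylbut-2-en-1-yl)cyclohex-1-en-1-yl]penta-1,4-dien-3-ol (both C3 epimers)
Conditions: CH2=CHMgBr (1.5 equiv), THF, −20 → 0 °C; aq. NH4Cl
Reagents that add atoms: vinylmagnesium bromide, C=C[Mg]Br
Why: 1,2-Addition of the vinyl Grignard reagent to the methyl ketone of a β-ionone gives the tertiary doubly allylic alcohol as both carbinol epimers, a centre that is lost in step 8.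

**Step 8**
Reactants: 12 (1E)-3-methyl-1-[(5R)-2,6,6-trimethyl-5-(3-methylbut-2-en-1-yl)cyclohex-1-en-1-yl]penta-1,4-dien-3-ol
Product: 13 {(2E,4E)-3-methyl-5-[(5R)-2,6,6-trimethyl-5-(3-methylbut-2-en-1-yl)cyclohex-1-en-1-yl]penta-2,4-dien-1-yl}triphenylphosphonium bromide
Conditions: PPh3·HBr (1.0 equiv), MeOH, 0 °C → rt
Reagents that add atoms: triphenylphosphine hydrobromide, [Br-].c1ccc(cc1)[PH+](c1ccccc1)c1ccccc1
Why: The weak acid PPh3·HBr ionises the tertiary doubly allylic alcohol to a pentadienyl cation that PPh3 captures at the primary terminus (allylic transposition, standard C15 Wittig salt formation), and it is too weak to protonate the isolated prenyl alkene.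

**Step 9**
Reactants: 13 the C15 phosphonium bromide of the prenyl-bearing ring; 14 (2E,4E,6E)-2,7-dimethylocta-2,4,6-trienedial (3 equiv)
Product: 16 (2E,4E,6E,8E,10E,12E)-2,7,11-trimethyl-13-[(5R)-2,6,6-trimethyl-5-(3-methylbut-2-en-1-yl)cyclohex-1-en-1-yl]trideca-2,4,6,8,10,12-hexaenal, via phosphorus ylide 15 (not isolated)
Conditions: NaOMe (1.1 equiv), CH2Cl2/MeOH, −10 °C → rt (13 added slowly to 14); then heptane, reflux (Z → E)
Reagents that add atoms: none
Why: Wittig reaction of the semi-stabilised ylide with an excess of the symmetrical dialdehyde should stop after one olefination, and heating equilibrates the new C11=C12 alkene to the E isomer.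

**Step 10**
Reactants: 17 (S)-(−)-limonene
Product: 19 (3S)-6-oxo-3-(prop-1-en-2-yl)heptanal, via limonene ozonide 18 (not isolated)
Conditions: O3 (1.0 equiv, Sudan Red 7B end point), CH2Cl2, −78 °C; then PPh3, −78 °C → rt
Reagents that add atoms: ozone, [O-][O+]=O
Why: As in step 1, selective Criegee ozonolysis of the trisubstituted ring alkene opens the limonene ring and leaves the isopropenyl group and the stereocentre intact.

**Step 11**
Reactants: 19 (3S)-6-oxo-3-(prop-1-en-2-yl)heptanal
Product: 20 (5S)-5-(prop-1-en-2-yl)oct-7-en-2-one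
Conditions: Ph3PCH3Br, KN(SiMe3)2, THF, 0 °C; then 19, −78 → 0 °C
Reagents that add atoms: methyltriphenylphosphonium bromide, C[P+](c1ccccc1)(c1ccccc1)c1ccccc1.[Br-]
Why: Aldehyde-selective Wittig methylenation as in step 2.

**Step 12**
Reactants: 20 (5S)-5-(prop-1-en-2-yl)oct-7-en-2-one
Product: 21 (6S)-3-methyl-6-(prop-1-en-2-yl)non-8-en-1-yn-3-ol (both C3 epimers)
Conditions: HC≡CMgBr (1.5 equiv), THF, 0 °C → rt; aq. NH4Cl
Reagents that add atoms: ethynylmagnesium bromide, C#C[Mg]Br
Why: Grignard 1,2-addition of the acetylide to the methyl ketone as in step 3, the new carbinol centre being erased in step 13.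

**Step 13**
Reactants: 21 (6S)-3-methyl-6-(prop-1-en-2-yl)non-8-en-1-yn-3-ol
Product: 25 (3E,9S)-6-methyl-9-(prop-1-en-2-yl)dodeca-3,5,11-trien-2-one (5E/5Z mixture), via mixed ketal 22 (not isolated), via isopropenyl ether 23 (not isolated), via allenyl ketone 24 (not isolated)
Conditions: 2-methoxypropene (3 equiv), p-TsOH (0.5 mol%), toluene, 100 °C (sealed); then NaOMe (10 mol%), MeOH, 0 °C
Reagents that add atoms: 2-methoxypropene, COC(C)=C
Why: Saucy–Marbet propargyl Claisen rearrangement and base-mediated isomerisation of the allenyl ketone to the conjugated dienone, as in step 4.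

**Step 14**
Reactants: 25 (3E,9S)-6-methyl-9-(prop-1-en-2-yl)dodeca-3,5,11-trien-2-one
Product: 26 (E)-4-[(5S)-2,6,6-trimethyl-5-(prop-2-en-1-yl)cyclohex-1-en-1-yl]but-3-en-2-one
Conditions: conc. H2SO4 (4 equiv), CH2Cl2, −20 → −10 °C, 10 min; then ice/NaHCO3
Reagents that add atoms: none
Why: Protonation of the 1,1-disubstituted isopropenyl alkene gives the tertiary cation at C1', which is captured by C6' of the C5'=C6' alkene through a chair-like transition state with the allyl group equatorial; the resulting C5' cation loses H6' so that the new tetrasubstituted C5'=C6' alkene ends in conjugation with the enone. The closest known reaction type is the sulfuric acid cyclization of pseudoionone to β-ionone (and of pseudoirones to irones), and the closure also copies the cyclase step of C50 carotenoid biosynthesis. The ring closes in the 6-endo-trig mode with respect to the C5'=C6' alkene, forming the C1'–C6' bond and with it the quaternary gem-dimethyl carbon next to the stereocentre. No new stereocentre is created: C2' (S) is the former C4 of (S)-limonene and is a spectator, so it is controlled by the starting material as long as ring closure outruns a 1,2-hydride shift from C2' to C1', which the low temperature, the short contact time and the pre-folded chair are meant to secure. The step needs chemoselective protonation of the isopropenyl group (tertiary cation) over the monosubstituted allyl alkene (secondary cation), given by the difference in cation stability, and regioselective proton loss to the C5'=C6' isomer, given by conjugation with the enone under equilibrating strongly acidic conditions.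

**Step 15**
Reactants: 26 (E)-4-[(5S)-2,6,6-trimethyl-5-(prop-2-en-1-yl)cyclohex-1-en-1-yl]but-3-en-2-one; 27 2-methylidenepropane-1,3-diyl diacetate (4 equiv)
Product: 28 (E)-4-{(5S)-5-[4-acetoxy-3-(acetoxymethyl)but-2-en-1-yl]-2,6,6-trimethylcyclohex-1-en-1-yl}but-3-en-2-one
Conditions: second-generation Hoveyda–Grubbs catalyst RuCl2(=CH-C6H4-2-O-i-Pr)(H2IMes) (2 × 5 mol%), CH2Cl2, 40 °C
Reagents that add atoms: none
Why: Olefin cross-metathesis of the terminal allyl alkene with a symmetrical 1,1-disubstituted alkene gives the trisubstituted alkene with no E/Z issue, and the other alkenes of 26 (tetrasubstituted ring alkene, conjugated enone) are inert.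

**Step 16**
Reactants: 28 (E)-4-{(5S)-5-[4-acetoxy-3-(acetoxymethyl)but-2-en-1-yl]-2,6,6-trimethylcyclohex-1-en-1-yl}but-3-en-2-one
Product: 29 (1E)-1-{(5S)-5-[4-hydroxy-3-(hydroxymethyl)but-2-en-1-yl]-2,6,6-trimethylcyclohex-1-en-1-yl}-3-methylpenta-1,4-dien-3-ol (both C3 epimers)
Conditions: CH2=CHMgBr (7 equiv), THF, −20 °C → rt; aq. NH4Cl
Reagents that add atoms: vinylmagnesium bromide, C=C[Mg]Br
Why: Excess vinyl Grignard reagent adds 1,2 to the methyl ketone and at the same time cleaves both acetates by double addition, so the tertiary carbinol and the free allylic diol are reached in one operation (Grignard addition).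

**Step 17**
Reactants: 29 (1E)-1-{(5S)-5-[4-hydroxy-3-(hydroxymethyl)but-2-en-1-yl]-2,6,6-trimethylcyclohex-1-en-1-yl}-3-methylpenta-1,4-dien-3-ol
Product: 30 {(2E,4E)-5-{(5S)-5-[4-hydroxy-3-(hydroxymethyl)but-2-en-1-yl]-2,6,6-trimethylcyclohex-1-en-1-yl}-3-methylpenta-2,4-dien-1-yl}triphenylphosphonium bromide
Conditions: PPh3·HBr (1.0 equiv), MeOH, 0 °C → rt
Reagents that add atoms: triphenylphosphine hydrobromide, [Br-].c1ccc(cc1)[PH+](c1ccccc1)c1ccccc1
Why: PPh3·HBr should selectively ionise the tertiary doubly allylic alcohol, whose cation is delocalised over the triene, while the primary allylic alcohols of the side chain would give a far less stabilised allyl cation bearing an electron-withdrawing hydroxymethyl group and are left alone (C15 Wittig salt formation with allylic transposition).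

**Step 18**
Reactants: 16 the C30 apo-aldehyde carrying the prenyl ring; 30 the C15 phosphonium bromide of the diol ring (1.2 equiv)
Product: 32 (2R,2'S)-2-(3-methylbut-2-en-1-yl)-2'-[4-hydroxy-3-(hydroxymethyl)but-2-en-1-yl]-β,β-carotene (target), via phosphorus ylide 31 (not isolated)
Conditions: 1,2-epoxybutane, EtOH, reflux (Ar, dark); then heptane, reflux (Z → E), crystallisation
Reagents that add atoms: none
Why: Wittig reaction under neutral epoxide conditions (bromide opens 1,2-epoxybutane and the alkoxide forms the ylide) tolerates the free diol and forms C11'=C12', and heating equilibrates the polyene to the all-E target.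

**Compound list**
1 | (R)-(+)-limonene | CC1=CC[C@@H](CC1)C(C)=C | starting material
2 | ozonide of 1 (1,2,4-trioxolane across the former ring alkene, mixture at the ozonide carbons) | CC12CC[C@H](CC(OO1)O2)C(C)=C | intermediate (not isolated)
3 | (3R)-6-oxo-3-(prop-1-en-2-yl)heptanal | CC(=O)CC[C@H](CC=O)C(C)=C | intermediate
4 | (5R)-5-(prop-1-en-2-yl)oct-7-en-2-one | CC(=O)CC[C@H](CC=C)C(C)=C | intermediate
5 | (6R)-3-methyl-6-(prop-1-en-2-yl)non-8-en-1-yn-3-ol (both C3 epimers) | C#CC(C)(O)CC[C@H](CC=C)C(C)=C | intermediate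
6 | 2-methoxyprop-2-yl mixed ketal of 5 | C#CC(C)(OC(C)(C)OC)CC[C@H](CC=C)C(C)=C | intermediate (not isolated)
7 | isopropenyl ether of 5 | C#CC(C)(OC(C)=C)CC[C@H](CC=C)C(C)=C | intermediate (not isolated)
8 | (9R)-6-methyl-9-(prop-1-en-2-yl)dodeca-4,5,11-trien-2-one (allenyl ketone) | CC(=O)CC=C=C(C)CC[C@H](CC=C)C(C)=C | intermediate (not isolated)
9 | (3E,9R)-6-methyl-9-(prop-1-en-2-yl)dodeca-3,5,11-trien-2-one (5E/5Z mixture, 5E drawn) | CC(=O)/C=C/C=C(\C)CC[C@H](CC=C)C(C)=C | intermediate
10 | (E)-4-[(5R)-2,6,6-trimethyl-5-(prop-2-en-1-yl)cyclohex-1-en-1-yl]but-3-en-2-one | CC(=O)/C=C/C1=C(C)CC[C@H](CC=C)C1(C)C | intermediate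
11 | (E)-4-[(5R)-2,6,6-trimethyl-5-(3-methylbut-2-en-1-yl)cyclohex-1-en-1-yl]but-3-en-2-one | CC(=O)/C=C/C1=C(C)CC[C@H](CC=C(C)C)C1(C)C | intermediate
12 | (1E)-3-methyl-1-[(5R)-2,6,6-trimethyl-5-(3-methylbut-2-en-1-yl)cyclohex-1-en-1-yl]penta-1,4-dien-3-ol (both C3 epimers) | C=CC(C)(O)/C=C/C1=C(C)CC[C@H](CC=C(C)C)C1(C)C | intermediate
13 | {(2E,4E)-3-methyl-5-[(5R)-2,6,6-trimethyl-5-(3-methylbut-2-en-1-yl)cyclohex-1-en-1-yl]penta-2,4-dien-1-yl}triphenylphosphonium bromide | C/C(=C\C[P+](c1ccccc1)(c1ccccc1)c1ccccc1)/C=C/C1=C(C)CC[C@H](CC=C(C)C)C1(C)C.[Br-] | intermediate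
14 | (2E,4E,6E)-2,7-dimethylocta-2,4,6-trienedial | O=C/C(C)=C/C=C/C=C(C)/C=O | starting material
15 | ylide of 13 | C/C(=C\C=P(c1ccccc1)(c1ccccc1)c1ccccc1)/C=C/C1=C(C)CC[C@H](CC=C(C)C)C1(C)C | intermediate (not isolated)
16 | (2E,4E,6E,8E,10E,12E)-2,7,11-trimethyl-13-[(5R)-2,6,6-trimethyl-5-(3-methylbut-2-en-1-yl)cyclohex-1-en-1-yl]trideca-2,4,6,8,10,12-hexaenal | CC(C)=CC[C@H]1CCC(C)=C(/C=C/C(C)=C/C=C/C(C)=C/C=C/C=C(C)/C=O)C1(C)C | intermediate
17 | (S)-(−)-limonene | CC1=CC[C@H](CC1)C(C)=C | starting material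
18 | ozonide of 17 (mixture at the ozonide carbons) | CC12CC[C@@H](CC(OO1)O2)C(C)=C | intermediate (not isolated)
19 | (3S)-6-oxo-3-(prop-1-en-2-yl)heptanal | CC(=O)CC[C@@H](CC=O)C(C)=C | intermediate
20 | (5S)-5-(prop-1-en-2-yl)oct-7-en-2-one | CC(=O)CC[C@@H](CC=C)C(C)=C | intermediate
21 | (6S)-3-methyl-6-(prop-1-en-2-yl)non-8-en-1-yn-3-ol (both C3 epimers) | C#CC(C)(O)CC[C@@H](CC=C)C(C)=C | intermediate
22 | 2-methoxyprop-2-yl mixed ketal of 21 | C#CC(C)(OC(C)(C)OC)CC[C@@H](CC=C)C(C)=C | intermediate (not isolated)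
23 | isopropenyl ether of 21 | C#CC(C)(OC(C)=C)CC[C@@H](CC=C)C(C)=C | intermediate (not isolated)
24 | (9S)-6-methyl-9-(prop-1-en-2-yl)dodeca-4,5,11-trien-2-one (allenyl ketone) | CC(=O)CC=C=C(C)CC[C@@H](CC=C)C(C)=C | intermediate (not isolated)
25 | (3E,9S)-6-methyl-9-(prop-1-en-2-yl)dodeca-3,5,11-trien-2-one (5E/5Z mixture, 5E drawn) | CC(=O)/C=C/C=C(\C)CC[C@@H](CC=C)C(C)=C | intermediate
26 | (E)-4-[(5S)-2,6,6-trimethyl-5-(prop-2-en-1-yl)cyclohex-1-en-1-yl]but-3-en-2-one | CC(=O)/C=C/C1=C(C)CC[C@@H](CC=C)C1(C)C | intermediate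
27 | 2-methylidenepropane-1,3-diyl diacetate | CC(=O)OCC(=C)COC(C)=O | starting material
28 | (E)-4-{(5S)-5-[4-acetoxy-3-(acetoxymethyl)but-2-en-1-yl]-2,6,6-trimethylcyclohex-1-en-1-yl}but-3-en-2-one | CC(=O)/C=C/C1=C(C)CC[C@@H](CC=C(COC(C)=O)COC(C)=O)C1(C)C | intermediate
29 | (1E)-1-{(5S)-5-[4-hydroxy-3-(hydroxymethyl)but-2-en-1-yl]-2,6,6-trimethylcyclohex-1-en-1-yl}-3-methylpenta-1,4-dien-3-ol (both C3 epimers) | C=CC(C)(O)/C=C/C1=C(C)CC[C@@H](CC=C(CO)CO)C1(C)C | intermediate
30 | {(2E,4E)-5-{(5S)-5-[4-hydroxy-3-(hydroxymethyl)but-2-en-1-yl]-2,6,6-trimethylcyclohex-1-en-1-yl}-3-methylpenta-2,4-dien-1-yl}triphenylphosphonium bromide | C/C(=C\C[P+](c1ccccc1)(c1ccccc1)c1ccccc1)/C=C/C1=C(C)CC[C@@H](CC=C(CO)CO)C1(C)C.[Br-] | intermediate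
31 | ylide of 30 | C/C(=C\C=P(c1ccccc1)(c1ccccc1)c1ccccc1)/C=C/C1=C(C)CC[C@@H](CC=C(CO)CO)C1(C)C | intermediate (not isolated)
32 | (2R,2'S)-2-(3-methylbut-2-en-1-yl)-2'-[4-hydroxy-3-(hydroxymethyl)but-2-en-1-yl]-β,β-carotene | CC(C)=CC[C@H]1CCC(C)=C(/C=C/C(C)=C/C=C/C(C)=C/C=C/C=C(C)/C=C/C=C(C)/C=C/C2=C(C)CC[C@@H](CC=C(CO)CO)C2(C)C)C1(C)C | target

**Totals**
Total step count: 18. Longest linear sequence: 10 steps (steps 1–9, then step 18).

**Steps most likely to fail**

Step 14 (step 5 is the same operation on the enantiomeric substrate and serves as its rehearsal). Three processes may spoil it. The open C1' cation may live long enough for a 1,2-hydride shift from C2', or for loss and return of the C2' proton, which would erode the configuration. The concentrated acid may slowly protonate the allyl alkene. The ring alkene may not migrate fully into conjugation. The fallback sets out from ketone 20 and comes back at 26; it closes the ring onto a far more nucleophilic enol in a mild medium and fixes the alkene position separately. Acylation of 20 at the methyl group (NaH, dimethyl carbonate) should give methyl (6S)-3-oxo-6-(prop-1-en-2-yl)non-8-enoate F1. SnCl4 in CH2Cl2 should cyclize it (olefinic β-keto ester cyclization) to methyl (3S)-2,2-dimethyl-6-oxo-3-(prop-2-en-1-yl)cyclohexane-1-carboxylate F2. NaH and ClP(O)(OEt)2 should convert this into methyl (5S)-2-[(diethoxyphosphoryl)oxy]-6,6-dimethyl-5-(prop-2-en-1-yl)cyclohex-1-ene-1-carboxylate F3. Me2CuLi should replace the phosphate by methyl to give methyl (5S)-2,6,6-trimethyl-5-(prop-2-en-1-yl)cyclohex-1-ene-1-carboxylate F4. Reduction with i-Bu2AlH should give [(5S)-2,6,6-trimethyl-5-(prop-2-en-1-yl)cyclohex-1-en-1-yl]methanol F5, and MnO2 should oxidise it to (5S)-2,6,6-trimethyl-5-(prop-2-en-1-yl)cyclohex-1-ene-1-carbaldehyde F6. Aldol condensation with acetone (NaOH) then returns 26.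

Step 15. Productive metathesis of the 1,1-disubstituted partner may be slow, so that homodimerisation of 26 and catalyst decay win before the trisubstituted alkene forms. The fallback sets out from 26 and comes back at 28; it replaces metathesis by carbonyl olefination. Dihydroxylation of the terminal alkene (OsO4 cat., N-methylmorpholine N-oxide) should give (E)-4-[(5S)-5-(2,3-dihydroxypropyl)-2,6,6-trimethylcyclohex-1-en-1-yl]but-3-en-2-one F7. Cleavage with NaIO4 should give 2-{(1S)-2,2,4-trimethyl-3-[(1E)-3-oxobut-1-en-1-yl]cyclohex-3-en-1-yl}acetaldehyde F8. Knoevenagel condensation with dimethyl malonate (TiCl4, pyridine) should give dimethyl 2-(2-{(1S)-2,2,4-trimethyl-3-[(1E)-3-oxobut-1-en-1-yl]cyclohex-3-en-1-yl}ethylidene)propanedioate F9. i-Bu2AlH should reduce both esters and the ketone to (E)-4-{(5S)-5-[4-hydroxy-3-(hydroxymethyl)but-2-en-1-yl]-2,6,6-trimethylcyclohex-1-en-1-yl}but-3-en-2-ol F10. Acetylation of the two primary alcohols only (AcCl, 2,4,6-collidine, −78 °C) should give (E)-4-{(5S)-5-[4-acetoxy-3-(acetoxymethyl)but-2-en-1-yl]-2,6,6-trimethylcyclohex-1-en-1-yl}but-3-en-2-ol F11. MnO2 oxidation of the secondary allylic alcohol then returns 28.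

Step 17. Chemoselectivity may be lost: ionisation or bromide displacement at the primary allylic alcohols of the side chain may compete with reaction at the tertiary carbinol. The fallback sets out from 29 and comes back at 30; it masks the diol during salt formation. Silylation of the two primary alcohols (t-BuPh2SiCl, imidazole) should give (1E)-1-{(5S)-5-[4-(tert-butyldiphenylsilyloxy)-3-(tert-butyldiphenylsilyloxymethyl)but-2-en-1-yl]-2,6,6-trimethylcyclohex-1-en-1-yl}-3-methylpenta-1,4-dien-3-ol F12. PPh3·HBr in CH2Cl2 should then give the bis-silylated C15 phosphonium bromide F13. Desilylation with Bu4NF buffered with AcOH returns 30.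

**Further compounds**
F1 | step 14 | methyl (6S)-3-oxo-6-(prop-1-en-2-yl)non-8-enoate | COC(=O)CC(=O)CC[C@@H](CC=C)C(C)=C
F2 | step 14 | methyl (3S)-2,2-dimethyl-6-oxo-3-(prop-2-en-1-yl)cyclohexane-1-carboxylate | COC(=O)C1C(=O)CC[C@@H](CC=C)C1(C)C
F3 | step 14 | methyl (5S)-2-[(diethoxyphosphoryl)oxy]-6,6-dimethyl-5-(prop-2-en-1-yl)cyclohex-1-ene-1-carboxylate | COC(=O)C1=C(OP(=O)(OCC)OCC)CC[C@@H](CC=C)C1(C)C
F4 | step 14 | methyl (5S)-2,6,6-trimethyl-5-(prop-2-en-1-yl)cyclohex-1-ene-1-carboxylate | COC(=O)C1=C(C)CC[C@@H](CC=C)C1(C)C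
F5 | step 14 | [(5S)-2,6,6-trimethyl-5-(prop-2-en-1-yl)cyclohex-1-en-1-yl]methanol | OCC1=C(C)CC[C@@H](CC=C)C1(C)C
F6 | step 14 | (5S)-2,6,6-trimethyl-5-(prop-2-en-1-yl)cyclohex-1-ene-1-carbaldehyde | O=CC1=C(C)CC[C@@H](CC=C)C1(C)C
F7 | step 15 | (E)-4-[(5S)-5-(2,3-dihydroxypropyl)-2,6,6-trimethylcyclohex-1-en-1-yl]but-3-en-2-one | CC(=O)/C=C/C1=C(C)CC[C@@H](CC(O)CO)C1(C)C
F8 | step 15 | 2-{(1S)-2,2,4-trimethyl-3-[(1E)-3-oxobut-1-en-1-yl]cyclohex-3-en-1-yl}acetaldehyde | CC(=O)/C=C/C1=C(C)CC[C@@H](CC=O)C1(C)C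
F9 | step 15 | dimethyl 2-(2-{(1S)-2,2,4-trimethyl-3-[(1E)-3-oxobut-1-en-1-yl]cyclohex-3-en-1-yl}ethylidene)propanedioate | CC(=O)/C=C/C1=C(C)CC[C@@H](CC=C(C(=O)OC)C(=O)OC)C1(C)C
F10 | step 15 | (E)-4-{(5S)-5-[4-hydroxy-3-(hydroxymethyl)but-2-en-1-yl]-2,6,6-trimethylcyclohex-1-en-1-yl}but-3-en-2-ol | CC(O)/C=C/C1=C(C)CC[C@@H](CC=C(CO)CO)C1(C)C
F11 | step 15 | (E)-4-{(5S)-5-[4-acetoxy-3-(acetoxymethyl)but-2-en-1-yl]-2,6,6-trimethylcyclohex-1-en-1-yl}but-3-en-2-ol | CC(O)/C=C/C1=C(C)CC[C@@H](CC=C(COC(C)=O)COC(C)=O)C1(C)C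
F12 | step 17 | (1E)-1-{(5S)-5-[4-(tert-butyldiphenylsilyloxy)-3-(tert-butyldiphenylsilyloxymethyl)but-2-en-1-yl]-2,6,6-trimethylcyclohex-1-en-1-yl}-3-methylpenta-1,4-dien-3-ol | C=CC(C)(O)/C=C/C1=C(C)CC[C@@H](CC=C(CO[Si](c2ccccc2)(c2ccccc2)C(C)(C)C)CO[Si](c2ccccc2)(c2ccccc2)C(C)(C)C)C1(C)C
F13 | step 17 | {(2E,4E)-5-{(5S)-5-[4-(tert-butyldiphenylsilyloxy)-3-(tert-butyldiphenylsilyloxymethyl)but-2-en-1-yl]-2,6,6-trimethylcyclohex-1-en-1-yl}-3-methylpenta-2,4-dien-1-yl}triphenylphosphonium bromide | C/C(=C\C[P+](c1ccccc1)(c1ccccc1)c1ccccc1)/C=C/C1=C(C)CC[C@@H](CC=C(CO[Si](c2ccccc2)(c2ccccc2)C(C)(C)C)CO[Si](c2ccccc2)(c2ccccc2)C(C)(C)C)C1(C)C.[Br-]
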